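**Plan**
- Retrosynthesis cuts, in order: the C8–O acyl bond (coumarate); the C4–H bond back to a C4 tertiary carbinol; the C8–O/C7–H pair (hydration of C7=C8); C8–C9 and C6–C7 together ([5+2]); the cyclopropane bonds C1–C6/C5–C6; and C1–C5 (enyne metathesis).
- Enabling feature: C9=C10(CH3)–C1 together with the C1–C5–C6 triangle is a 1-isopropenylbicyclo[3.1.0]hexane, i.e. a vinylcyclopropane carrying ring A, and C7–C8 with C11 is 2-methylbut-3-yn-2-ol.
- Forward: ring A by ring-closing enyne metathesis of a linalool-derived enyne, then the cyclopropane, then ring B by rhodium-catalysed [5+2] cycloaddition with the alkynol, then functional-group adjustment and esterification.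
- Stereochemistry: the C4 carbinol of (S)-linalool directs the cyclopropanation and so fixes C5; syn hydroboration sets C7/C8 trans; C4 is finally reset by hydrogen-atom transfer anti to C6 once its oxygen has served; the E alkene comes from 4-hydroxycinnamic acid.

Key step: step 7

Remark: guaiane numbering is used (ring A C1–C5; ring B C1, C5–C10; C14 on C10, C15 on C4, C11 on C7), and (S)-(+)-linalool of high enantiomeric purity is assumed to be purchasable.

Step 1
Reactants: 1 (S)-linalool
Product: 3 (5S)-5-ethenyl-5-methyloxolan-2-ol, via ozonide 2 (not isolated)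
Conditions: O3 (1.0 equiv), CH2Cl2, −78 °C; then Me2S, −78 °C to rt
Reagents that add atoms: ozone, [O-][O+]=O
Why: Chemoselective ozonolysis (Criegee cleavage, reductive work-up): ozone should attack the electron-rich trisubstituted alkene much faster than the vinyl group, acetone is lost, and the hydroxy aldehyde closes to the lactol with the carbinol stereocentre untouched.

Step 2
Reactants: 3 (5S)-5-ethenyl-5-methyloxolan-2-ol
Product: 4 (3S)-3-methylhept-1-en-6-yn-3-ol
Conditions: dimethyl (1-diazo-2-oxopropyl)phosphonate, K2CO3, MeOH, 0 °C to rt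
Reagents that add atoms: dimethyl (1-diazo-2-oxopropyl)phosphonate, CC(=O)C(=[N+]=[N-])P(=O)(OC)OC
Why: Seyferth–Gilbert homologation with the Ohira–Bestmann reagent: the lactol opens to its hydroxy aldehyde under K2CO3/MeOH and is converted into the terminal alkyne, adding the carbon that becomes C10 without touching the carbinol centre.

Step 3
Reactants: 4 (3S)-3-methylhept-1-en-6-yn-3-ol
Product: 6 (3S)-3-methyloct-1-en-6-yn-3-ol, via dilithium salt 5 (not isolated)
Conditions: n-BuLi (2.1 equiv), THF, −78 to 0 °C; then MeI (1.1 equiv), −78 °C to rt; H2O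
Reagents that add atoms: iodomethane, CI; n-butyllithium, [Li]CCCC (lithium of 5 only)
Why: Acetylide alkylation: the lithium acetylide is far more nucleophilic towards MeI than the hindered tertiary lithium alkoxide, so the methyl (the later C14) should go on carbon.

Step 4
Reactants: 6 (3S)-3-methyloct-1-en-6-yn-3-ol
Product: 7 (1S)-1-methyl-3-(prop-1-en-2-yl)cyclopent-2-en-1-ol
Conditions: second-generation Grubbs catalyst RuCl2(=CHPh)(PCy3)(H2IMes) (3 mol %), CH2Cl2, 40 °C
Reagents that add atoms: none
Why: Ring-closing enyne metathesis (exo mode): the ruthenium carbene formed at the vinyl group adds across the alkyne, closing ring A as the C1=C5 cyclopentene and leaving the former vinyl CH2 on C10 as the isopropenyl group; no stereocentre is made or touched, and free allylic hydroxyls are well tolerated.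

Step 5
Reactants: 7 (1S)-1-methyl-3-(prop-1-en-2-yl)cyclopent-2-en-1-ol; 8 diiodomethane
Product: 10 (1R,2S,5R)-2-methyl-5-(prop-1-en-2-yl)bicyclo[3.1.0]hexan-2-ol, via ethylzinc alkoxide 9 (not isolated)
Conditions: Et2Zn (2.2 equiv), CH2I2 (2.2 equiv), CH2Cl2, −10 to 0 °C; aq NH4Cl
Reagents that add atoms: diethylzinc, CC[Zn]CC (ethylzinc group of 9 only)
Why: Hydroxyl-directed Simmons–Smith cyclopropanation (Furukawa conditions): the zinc alkoxide delivers the carbenoid to the neighbouring ring alkene C1=C5 on the face of the oxygen, which sets C1 and C5 with the new methylene C6 syn to the C4 oxygen and should spare the remote isopropenyl alkene.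

Step 6
Reactants: 10 (1R,2S,5R)-2-methyl-5-(prop-1-en-2-yl)bicyclo[3.1.0]hexan-2-ol
Product: 11 triethyl{[(1R,2S,5R)-2-methyl-5-(prop-1-en-2-yl)bicyclo[3.1.0]hexan-2-yl]oxy}silane
Conditions: Et3SiOTf, 2,6-lutidine, CH2Cl2, −78 °C
Reagents that add atoms: triethylsilyl trifluoromethanesulfonate, CC[Si](CC)(CC)OS(=O)(=O)C(F)(F)F
Why: Silyl ether formation with a silyl triflate and a hindered base, the standard way to cap a tertiary alcohol, so that the cyclopropylcarbinol cannot ionise in the next step; stereocentres are unchanged.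

Step 7
Reactants: 11 triethyl{[(1R,2S,5R)-2-methyl-5-(prop-1-en-2-yl)bicyclo[3.1.0]hexan-2-yl]oxy}silane; 12 2-methylbut-3-yn-2-ol
Product: 13 (4S,5R)-4-(triethylsilyloxy)guaia-1(10),7-dien-11-ol
Conditions: [Rh(CO)2Cl]2 (5 mol %), 12 (3 equiv), 1,2-dichloroethane, 80 °C
Reagents that add atoms: none
Why: Proposed new method: [Rh(CO)2Cl]2 (monovalent rhodium) should bind the isopropenyl alkene of 11 and insert into the adjacent exocyclic cyclopropane bond C1–C6 with strain release, giving a σ,π-allyl rhodacycle (Rh–C6, allyl over C1–C10–C9); alkyne 12 then inserts at the allyl terminus C9 and C(sp2)–C(sp3) reductive elimination forms C6–C7, so ring B closes as a seven-membered ring by a formal [5+2] annulation that leaves the C1=C10 and C7=C8 alkenes. The closest known reaction type is the rhodium-catalysed intermolecular [5+2] cycloaddition of 1-alkyl- and 1-alkoxy-vinylcyclopropanes with alkynes; new here are the ring-fused, 1,1,2-trisubstituted cyclopropane and the methyl on the vinyl group. No stereocentre is formed, and C5 keeps the configuration set in step 5 because none of its bonds is broken. The step needs cleavage of C1–C6 and not of the ring-fusion bond C1–C5: C1–C6 is the less hindered bond, and opening C1–C5 would lead to a bridged bicyclo[4.3.1]decadiene with a bridgehead alkene. It also needs the alkyne to insert with its unsubstituted carbon C8 at C9, which the bulky C(CH3)2OH group should secure by staying away from the C–C bond formed in the insertion. The silyl ether keeps the cyclopropylcarbinol from ionising, and the excess of 12 should outrun β-hydride elimination of the rhodacycle.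

Step 8
Reactants: 13 (4S,5R)-4-(triethylsilyloxy)guaia-1(10),7-dien-11-ol
Product: 15 (4S,5R,7S,8S)-4-(triethylsilyloxy)guai-1(10)-ene-8,11-diol, via cyclic alkoxyborane 14 (not isolated)
Conditions: BH3·THF (2.5 equiv), THF, 0 °C to rt; then NaOH, H2O2, 0 °C to rt
Reagents that add atoms: hydrogen peroxide, OO; borane (as its THF complex), B (boron of 14 only)
Why: Brown hydroboration–oxidation: after the borane has bound the C11 hydroxyl, boron adds to the less substituted C8 and hydrogen to C7 in a syn fashion, expected from the face that carries H5 (away from the triethylsilyloxy group next to C6), so that oxidation with retention gives the C8 hydroxyl trans to the C7 side chain, while the tetrasubstituted C1=C10 alkene reacts far more slowly.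

Step 9
Reactants: 15 (4S,5R,7S,8S)-4-(triethylsilyloxy)guai-1(10)-ene-8,11-diol
Product: 17 (4S,5R,7S,8S)-8,11-(isopropylidenedioxy)guai-1(10)-en-4-ol, via triol 16 (not isolated)
Conditions: camphorsulfonic acid (cat.), MeOH, rt; evaporation; then 2,2-dimethoxypropane, acetone, rt
Reagents that add atoms: 2,2-dimethoxypropane, COC(C)(C)OC
Why: Acid-catalysed methanolysis of the tertiary silyl ether followed, in the same flask, by transacetalisation, which ties the 1,3-diol (C8 and C11 oxygens) into a six-membered isopropylidene acetal and leaves only the C4 hydroxyl free; no stereocentre is affected.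

Step 10
Reactants: 17 (4S,5R,7S,8S)-8,11-(isopropylidenedioxy)guai-1(10)-en-4-ol
Product: 18 methyl (4S,5R,7S,8S)-8,11-(isopropylidenedioxy)guai-1(10)-en-4-yl oxalate
Conditions: ClC(O)CO2Me, Et3N, DMAP, CH2Cl2, 0 °C to rt
Reagents that add atoms: methyl chlorooxoacetate, COC(=O)C(=O)Cl
Why: DMAP-catalysed acylation of the tertiary alcohol with the small, highly electrophilic methyl oxalyl chloride, with retention at C4.

Step 11
Reactants: 18 methyl (4S,5R,7S,8S)-8,11-(isopropylidenedioxy)guai-1(10)-en-4-yl oxalate
Product: 19 (4S,5S,7S,8S)-8,11-(isopropylidenedioxy)guai-1(10)-ene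
Conditions: Bu3SnH, AIBN (cat.), toluene, 100 °C
Reagents that add atoms: none
Why: Barton–McCombie-type radical deoxygenation of a tertiary methyl oxalate: the stannyl radical adds to the oxalate, the C4–O bond fragments to the planar tertiary radical, and hydrogen transfer from Bu3SnH to the face opposite the C5–C6 bond should put H4 cis to H5 and the methyl cis to C6, as in the target.

Step 12
Reactants: 19 (4S,5S,7S,8S)-8,11-(isopropylidenedioxy)guai-1(10)-ene
Product: 20 (4S,5S,7S,8S)-guai-1(10)-ene-8,11-diol
Conditions: AcOH/THF/H2O (3:1:1), 40 °C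
Reagents that add atoms: none
Why: Mild acid hydrolysis of the isopropylidene acetal, which the tetrasubstituted alkene and the tertiary alcohol tolerate; stereocentres are unchanged.

Step 13
Reactants: 21 4-hydroxycinnamic acid
Product: 22 (E)-3-(4-acetoxyphenyl)prop-2-enoic acid
Conditions: Ac2O, pyridine, rt; aqueous HCl work-up
Reagents that add atoms: acetic anhydride, CC(=O)OC(C)=O
Why: O-Acetylation of the phenol blocks it for the esterification; the carboxylic acid is recovered free after the aqueous acid work-up and the E alkene is untouched.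

Step 14
Reactants: 20 (4S,5S,7S,8S)-guai-1(10)-ene-8,11-diol; 22 (E)-3-(4-acetoxyphenyl)prop-2-enoic acid
Product: 23 (4S,5S,7S,8S)-11-hydroxyguai-1(10)-en-8-yl (E)-3-(4-acetoxyphenyl)prop-2-enoate
Conditions: DCC, DMAP (0.2 equiv), CH2Cl2, 0 °C to rt
Reagents that add atoms: none
Why: Steglich esterification: the carbodiimide-activated acid acylates the secondary C8 hydroxyl under DMAP catalysis while the tertiary C11 hydroxyl is too hindered to react, and C8 keeps its configuration because its C–O bond is not broken.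

Step 15
Reactants: 23 (4S,5S,7S,8S)-11-hydroxyguai-1(10)-en-8-yl (E)-3-(4-acetoxyphenyl)prop-2-enoate
Product: 24 (4S,5S,7S,8S)-11-hydroxyguai-1(10)-en-8-yl (E)-3-(4-hydroxyphenyl)prop-2-enoate
Conditions: K2CO3 (0.2 equiv), MeOH, 0 °C
Reagents that add atoms: none
Why: Base-catalysed transesterification with methanol should cleave the activated aryl acetate much faster than the hindered secondary cinnamate, freeing the phenol and giving the target.

**Compound list**
1 | (S)-linalool, (3S)-3,7-dimethylocta-1,6-dien-3-ol | C=C[C@@](C)(O)CCC=C(C)C | starting material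
2 | ozonide of 1, (3S)-5-(5,5-dimethyl-1,2,4-trioxolan-3-yl)-3-methylpent-1-en-3-ol | C=C[C@@](C)(O)CCC1OOC(C)(C)O1 | intermediate
3 | (5S)-5-ethenyl-5-methyloxolan-2-ol (anomer mixture; ring form of (4S)-4-hydroxy-4-methylhex-5-enal) | C=C[C@]1(C)CCC(O)O1 | intermediate
4 | (3S)-3-methylhept-1-en-6-yn-3-ol | C=C[C@@](C)(O)CCC#C | intermediate
5 | dilithium salt of 4 (lithium alkoxide, lithium acetylide) | C=C[C@@](C)(O[Li])CCC#C[Li] | intermediate
6 | (3S)-3-methyloct-1-en-6-yn-3-ol | C=C[C@@](C)(O)CCC#CC | intermediate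
7 | (1S)-1-methyl-3-(prop-1-en-2-yl)cyclopent-2-en-1-ol | CC(=C)C1=C[C@@](C)(O)CC1 | intermediate
8 | diiodomethane | ICI | starting material
9 | ethylzinc alkoxide of 7 | CC(=C)C1=C[C@@](C)(O[Zn]CC)CC1 | intermediate
10 | (1R,2S,5R)-2-methyl-5-(prop-1-en-2-yl)bicyclo[3.1.0]hexan-2-ol (cyclopropane CH2 syn to OH) | C=C(C)[C@@]12CC[C@](C)(O)[C@@H]1C2 | intermediate
11 | triethyl{[(1R,2S,5R)-2-methyl-5-(prop-1-en-2-yl)bicyclo[3.1.0]hexan-2-yl]oxy}silane | C=C(C)[C@@]12CC[C@](C)(O[Si](CC)(CC)CC)[C@@H]1C2 | intermediate
12 | 2-methylbut-3-yn-2-ol | C#CC(C)(C)O | starting material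
13 | (4S,5R)-4-(triethylsilyloxy)guaia-1(10),7-dien-11-ol | CC1=C2CC[C@](C)(O[Si](CC)(CC)CC)[C@@H]2CC(C(C)(C)O)=CC1 | intermediate
14 | cyclic alkoxyborane (1,2-oxaborolane joining C8 and the C11 oxygen) from 13 | CC1=C2CC[C@](C)(O[Si](CC)(CC)CC)[C@@H]2C[C@H](C(C)(C)O3)[C@@H](B3)C1 | intermediate
15 | (4S,5R,7S,8S)-4-(triethylsilyloxy)guai-1(10)-ene-8,11-diol | CC1=C2CC[C@](C)(O[Si](CC)(CC)CC)[C@@H]2C[C@H](C(C)(C)O)[C@@H](O)C1 | intermediate
16 | (4S,5R,7S,8S)-guai-1(10)-ene-4,8,11-triol | CC1=C2CC[C@](C)(O)[C@@H]2C[C@H](C(C)(C)O)[C@@H](O)C1 | intermediate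
17 | (4S,5R,7S,8S)-8,11-(isopropylidenedioxy)guai-1(10)-en-4-ol | CC1=C2CC[C@](C)(O)[C@@H]2C[C@H](C(C)(C)O3)[C@@H](OC3(C)C)C1 | intermediate
18 | methyl (4S,5R,7S,8S)-8,11-(isopropylidenedioxy)guai-1(10)-en-4-yl oxalate | CC1=C2CC[C@](C)(OC(=O)C(=O)OC)[C@@H]2C[C@H](C(C)(C)O3)[C@@H](OC3(C)C)C1 | intermediate
19 | (4S,5S,7S,8S)-8,11-(isopropylidenedioxy)guai-1(10)-ene | CC1=C2CC[C@H](C)[C@@H]2C[C@H](C(C)(C)O3)[C@@H](OC3(C)C)C1 | intermediate
20 | (4S,5S,7S,8S)-guai-1(10)-ene-8,11-diol | CC1=C2CC[C@H](C)[C@@H]2C[C@H](C(C)(C)O)[C@@H](O)C1 | intermediate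
21 | 4-hydroxycinnamic acid, (E)-3-(4-hydroxyphenyl)prop-2-enoic acid | OC(=O)/C=C/c1ccc(O)cc1 | starting material
22 | (E)-3-(4-acetoxyphenyl)prop-2-enoic acid | CC(=O)Oc1ccc(/C=C/C(=O)O)cc1 | intermediate
23 | (4S,5S,7S,8S)-11-hydroxyguai-1(10)-en-8-yl (E)-3-(4-acetoxyphenyl)prop-2-enoate | CC1=C2CC[C@H](C)[C@@H]2C[C@H](C(C)(C)O)[C@@H](OC(=O)/C=C/c2ccc(OC(C)=O)cc2)C1 | intermediate
24 | (4S,5S,7S,8S)-11-hydroxyguai-1(10)-en-8-yl (E)-3-(4-hydroxyphenyl)prop-2-enoate | CC1=C2CC[C@H](C)[C@@H]2C[C@H](C(C)(C)O)[C@@H](OC(=O)/C=C/c2ccc(O)cc2)C1 | target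

Total step count: 15. Longest linear sequence: 14 (steps 1–12, 14, 15).

**Steps most likely to fail**

Step 7. The rhodacycle may not form from the hindered, ring-fused cyclopropane, it may collapse by β-hydride elimination to dienes, or the alkyne may insert in the opposite sense. The fallback closes ring B by an oxyallyl cation [4+3] cycloaddition on the diene, which is known chemistry. It sets out from dienol 7. Its ethylzinc alkoxide 9 is treated with 1,1,3,3-tetrabromoacetone and further Et2Zn. The zinc-bound dibromo-oxyallyl cation should be delivered to the alkoxide face of the diene, forming C5–C6 and C8–C9 and giving dibromo ketone F1. Zn–Cu couple in methanolic NH4Cl reduces this to hydroxy ketone F2. Silylation as in step 6 gives silyl ether F3, and condensation with 2,4,6-triisopropylbenzenesulfonohydrazide gives hydrazone F4. Shapiro reaction (n-BuLi, 2.2 equiv, THF) should deprotonate on the less hindered C8 side and give vinyllithium F5. Trapping with acetone installs the C11 carbinol, and the route is rejoined at 13.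

Step 8. Borane may add to C7=C8 with poor facial selectivity, because the only stereocentre of ring B (C5) is remote from the alkene. The fallback replaces substrate control by reagent control. It sets out from 13, whose carbinol is masked with 1-(trimethylsilyl)imidazole as trimethylsilyl ether F6. Asymmetric hydroboration with monoisopinocampheylborane then follows, using the antipode that proves matched; the compound is drawn for the reagent made from (+)-α-pinene. This gives borane F7, which is oxidised in the flask (NaOH, H2O2) to alcohol F8. F8 is taken into the conditions of step 9, where the acidic methanol removes both silyl ethers, and the route is rejoined at 17.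

Step 11. Hydrogen transfer to the C4 radical may show poor facial selectivity, or the tertiary oxalate may eliminate thermally before it fragments. The fallback is dehydration followed by hydrogenation. It sets out from 17. Methyl N-(triethylammoniosulfonyl)carbamate (Burgess reagent, benzene, 50 °C) eliminates syn; since H5 is anti to the C4 oxygen, the C4=C5 alkene cannot form. The products should be endocyclic alkene F9 together with exocyclic alkene F10. Hydrogenation of the mixture (H2, PtO2, EtOAc) from the face opposite C6 should converge on 19, leaving the tetrasubstituted C1=C10 alkene intact.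

**Further compounds**
F1 | step 7 | (4S,5R)-6,8-dibromo-4-hydroxy-11,12,13-trinorguai-1(10)-en-7-one (epimers at C6 and C8) | CC1=C2CC[C@](C)(O)[C@@H]2C(Br)C(=O)C(Br)C1
F2 | step 7 | (4S,5R)-4-hydroxy-11,12,13-trinorguai-1(10)-en-7-one | CC1=C2CC[C@](C)(O)[C@@H]2CC(=O)CC1
F3 | step 7 | (4S,5R)-4-(triethylsilyloxy)-11,12,13-trinorguai-1(10)-en-7-one | CC1=C2CC[C@](C)(O[Si](CC)(CC)CC)[C@@H]2CC(=O)CC1
F4 | step 7 | 2,4,6-triisopropylbenzenesulfonylhydrazone of F3 | CC1=C2CC[C@](C)(O[Si](CC)(CC)CC)[C@@H]2CC(=NNS(=O)(=O)c2c(C(C)C)cc(C(C)C)cc2C(C)C)CC1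
F5 | step 7 | (4S,5R)-7-lithio-4-(triethylsilyloxy)-11,12,13-trinorguaia-1(10),7-diene | CC1=C2CC[C@](C)(O[Si](CC)(CC)CC)[C@@H]2CC([Li])=CC1
F6 | step 8 | (4S,5R)-4-(triethylsilyloxy)-11-(trimethylsilyloxy)guaia-1(10),7-diene | CC1=C2CC[C@](C)(O[Si](CC)(CC)CC)[C@@H]2CC(C(C)(C)O[Si](C)(C)C)=CC1
F7 | step 8 | (isopinocampheyl)[(4S,5R,7S,8S)-4-(triethylsilyloxy)-11-(trimethylsilyloxy)guai-1(10)-en-8-yl]borane | CC1=C2CC[C@](C)(O[Si](CC)(CC)CC)[C@@H]2C[C@H](C(C)(C)O[Si](C)(C)C)[C@@H](B[C@@H]3C[C@@H]4C[C@H]([C@H]3C)C4(C)C)C1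
F8 | step 8 | (4S,5R,7S,8S)-4-(triethylsilyloxy)-11-(trimethylsilyloxy)guai-1(10)-en-8-ol | CC1=C2CC[C@](C)(O[Si](CC)(CC)CC)[C@@H]2C[C@H](C(C)(C)O[Si](C)(C)C)[C@@H](O)C1
F9 | step 11 | (5S,7S,8S)-8,11-(isopropylidenedioxy)guaia-1(10),3-diene | CC1=C2CC=C(C)[C@@H]2C[C@H](C(C)(C)O3)[C@@H](OC3(C)C)C1
F10 | step 11 | (5S,7S,8S)-8,11-(isopropylidenedioxy)guaia-1(10),4(15)-diene | CC1=C2CCC(=C)[C@@H]2C[C@H](C(C)(C)O3)[C@@H](OC3(C)C)C1
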